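**Plan**

Ring numbering of the target: C1 (quaternary; CH3 and (E)-2-chlorovinyl), C2 (CH2), C3 (Cl and CH2Br), C4 (CHBr), C5 (CH2), C6 (CHCl).
Cuts: C4–Br, CH2–Br, C3–Cl and C6–Cl go back to C–O bonds; the chloroalkene C=C to an aldehyde plus CHCl3; the C3–CH2 bond to an enol triflate plus CO; last, the ring itself at C5=C6.
Enabling feature: with C5=C6 unsaturated, C1 carries the side-chain vinyl and the ring vinyl C6=C5 beside CH3 and C2, so it is an achiral divinyl carbon and the cyclohexane (the only ring) can be closed by a ring-closing metathesis that picks one of two enantiotopic vinyl groups.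
Forward order: acyclic chain (Johnson–Claisen makes the divinyl carbon, then allyl ketone, ketal) → cyclohexene → oxygen then chlorine at C6 → exocyclic carbon at C3 → chlorovinyl → C3/C4 oxirane → chlorine at C3 → both bromines.
Stereochemistry: C1 from the chiral molybdenum catalyst; C6 from a reagent-controlled CBS reduction followed by inversion with chloride; C3 and C4 from a Sharpless epoxidation (D-tartrate) with inversion at each carbon; the E-chloroalkene from the Takai–Utimoto reaction.

Key step: step 6

Assumption: the biphenolate is whichever enantiomer gives the (R) ring-closure product in a test reaction. The hand of every other chiral catalyst is provisional (in the CBS step the quaternary carbon is taken as the large ketone substituent); if a test reaction shows the opposite sense, the mirror-image catalyst is used.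

**Route**

Step 1
Reactants: 1 3-methylpent-2-en-4-yn-1-ol (E/Z mixture)
Product: 2 3-methylpenta-2,4-dien-1-ol
Conditions: H2 (1 atm), Pd/CaCO3 poisoned with Pb(OAc)2 (Lindlar catalyst), quinoline, hexane, 0 °C
Reagents that add atoms: none
Why: Lindlar semi-hydrogenation should stop at the diene because the poisoned palladium surface binds the alkyne far more strongly than an alkene, and the geometry of the trisubstituted alkene does not matter since its carbon becomes an achiral centre in the next step.

Step 2
Reactants: 2 3-methylpenta-2,4-dien-1-ol; 3 triethyl orthoacetate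
Product: 5 ethyl 3-methyl-3-vinylpent-4-enoate, via ketene acetal 4 (not isolated)
Conditions: MeC(OEt)3 (5 equiv), EtCO2H (5 mol %), 140 °C, EtOH distilled off
Reagents that add atoms: none
Why: Johnson–Claisen rearrangement, in which the [3,3] shift of the mixed ketene acetal forms the C–C bond at the methyl-bearing alkene carbon and so creates the quaternary carbon with two identical vinyl groups (no stereocentre).

Step 3
Reactants: 5 ethyl 3-methyl-3-vinylpent-4-enoate
Product: 6 N-methoxy-N,3-dimethyl-3-vinylpent-4-enamide
Conditions: MeNH(OMe)·HCl (1.5 equiv), i-PrMgCl (3 equiv), THF, −20 → 0 °C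
Reagents that add atoms: N,O-dimethylhydroxylamine hydrochloride, CNOC.Cl
Why: Weinreb amide formation by aminolysis of the ester with the chloromagnesium amide made in the flask, a direct one-step conversion that should tolerate the non-conjugated alkenes.

Step 4
Reactants: 6 N-methoxy-N,3-dimethyl-3-vinylpent-4-enamide; 7 allylmagnesium bromide
Product: 9 6-methyl-6-vinylocta-1,7-dien-4-one, via magnesium hemiaminal chelate 8 (not isolated)
Conditions: THF, −78 °C; then sat. aq. NH4Cl, −78 → 0 °C
Reagents that add atoms: none
Why: Grignard addition to a Weinreb amide stops at the chelated tetrahedral adduct, which releases the β,γ-unsaturated ketone only on cold, near-neutral quench, so neither double addition nor conjugation of the allyl double bond is expected.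

Step 5
Reactants: 9 6-methyl-6-vinylocta-1,7-dien-4-one; 10 1,2-bis(trimethylsilyloxy)ethane
Product: 11 2-allyl-2-(2-methyl-2-vinylbut-3-en-1-yl)-1,3-dioxolane
Conditions: TMSOTf (5 mol %), CH2Cl2, −78 → −30 °C; pyridine quench
Reagents that add atoms: none
Why: TMSOTf-catalysed ketalisation with the bis-silyl ether, driven by formation of hexamethyldisiloxane, runs aprotically at low temperature and should therefore leave the allyl double bond out of conjugation.

Step 6
Reactants: 11 2-allyl-2-(2-methyl-2-vinylbut-3-en-1-yl)-1,3-dioxolane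
Product: 12 (R)-7-methyl-7-vinyl-1,4-dioxaspiro[4.5]dec-8-ene
Conditions: Mo(N-2,6-i-Pr2C6H3)(CHCMe2Ph)[3,3'-di-tert-butyl-5,5',6,6'-tetramethylbiphenyl-2,2'-diolate] (5 mol %, the enantiomer that delivers 12), C6H6 (0.05 M), 22 °C, N2 sweep
Reagents that add atoms: none
Why: The molybdenum alkylidene first exchanges with the allyl terminus, the only unhindered monosubstituted alkene, and the new alkylidene adds in a [2+2] sense to one of the two vinyl groups on the quaternary carbon; cycloreversion of the molybdacyclobutane releases the cyclohexene and Mo=CH2, which re-enters the cycle with loss of ethylene. The closest known reaction type is the molybdenum-catalysed asymmetric ring-closing metathesis of achiral trienes to cycloalkenes with all-carbon quaternary stereocentres. The one ring formed, the six-membered carbocycle, is closed by ring-closing alkene metathesis of a 1,7-diene, which makes the C8=C9 double bond (C5=C6 of the target). The one new stereocentre, C7 (C1 of the target), is set without a bond being made to it, because the chiral biphenolate on molybdenum decides which enantiotopic vinyl group enters the metallacycle. The step needs site selectivity for initiation and enantiotopic-group selectivity for closure; the first is secured by the neopentyl-type shielding of both vinyl groups (which also cannot close a ring with each other), the second by the catalyst, and removal of ethylene keeps the closure from reversing.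

Step 7
Reactants: 12 (R)-7-methyl-7-vinyl-1,4-dioxaspiro[4.5]dec-8-ene
Product: 15 (R)-7-methyl-7-vinyl-1,4-dioxaspiro[4.5]dec-9-en-8-one, via allylic hydroperoxide 13 (not isolated), via allylic peracetate 14 (not isolated)
Conditions: O2, tetraphenylporphyrin (0.5 mol %), visible light, CH2Cl2, 0 °C; then Ac2O, pyridine, DMAP (cat.), 0 → 23 °C
Reagents that add atoms: dioxygen, O=O
Why: Schenck ene reaction of singlet oxygen, in which oxygen must bond to C8 because the only allylic hydrogens sit on C10 (C7 is quaternary) and the double bond moves to C9=C10, followed by acetylation and Kornblum–DeLaMare-type fragmentation of the secondary hydroperoxide to the enone, so the configuration at C8 is of no consequence here.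

Step 8
Reactants: 15 (R)-7-methyl-7-vinyl-1,4-dioxaspiro[4.5]dec-9-en-8-one
Product: 16 (7R,8S)-7-methyl-7-vinyl-1,4-dioxaspiro[4.5]dec-9-en-8-ol
Conditions: (R)-1-methyl-3,3-diphenyltetrahydro-1H,3H-pyrrolo[1,2-c][1,3,2]oxazaborole ((R)-Me-CBS, 20 mol %), catecholborane (1.5 equiv), toluene, −78 °C
Reagents that add atoms: none
Why: Corey–Bakshi–Shibata reduction, in which the ketone binds the oxazaborolidine with the quaternary C7 as the large group and hydride is delivered under reagent control to give the (8S) carbinol (hydroxyl cis to methyl), the methyl/vinyl pair on C7 exerting little bias of its own and catecholborane at −78 °C leaving the alkenes untouched.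

Step 9
Reactants: 16 (7R,8S)-7-methyl-7-vinyl-1,4-dioxaspiro[4.5]dec-9-en-8-ol
Product: 17 (7R,8R)-8-chloro-7-methyl-7-vinyl-1,4-dioxaspiro[4.5]dec-9-ene
Conditions: PPh3 (1.3 equiv), Cl3CC(O)CCl3, CH2Cl2, −20 → 0 °C
Reagents that add atoms: hexachloroacetone, ClC(Cl)(Cl)C(=O)C(Cl)(Cl)Cl
Why: Appel-type chlorination, in which chloride displaces the allylic alkoxyphosphonium with inversion to place chlorine cis to the vinyl group; elimination is impossible (C7 has no hydrogen, C9 is sp2), the allylic π-system offsets the neopentyl retardation, and attack at the other allyl terminus C10 is disfavoured by the adjacent ketal.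

Step 10
Reactants: 17 (7R,8R)-8-chloro-7-methyl-7-vinyl-1,4-dioxaspiro[4.5]dec-9-ene
Product: 18 (4R,5R)-4-chloro-5-methyl-5-vinylcyclohex-2-en-1-one
Conditions: 1 M aq. HCl, THF, 0 → 23 °C
Reagents that add atoms: water, O
Why: Acid-catalysed ketal hydrolysis through a conjugated oxocarbenium ion gives an enone that is already conjugated, so no double-bond migration can occur, and the allylic chloride should survive because its ionisation would place positive charge next to the carbonyl system.

Step 11
Reactants: 18 (4R,5R)-4-chloro-5-methyl-5-vinylcyclohex-2-en-1-one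
Product: 20 (4R,5R)-4-chloro-5-methyl-5-vinylcyclohex-1-en-1-yl trifluoromethanesulfonate, via lithium enolate 19 (not isolated)
Conditions: Li[(s-Bu)3BH] (1.05 equiv), THF, −78 °C; then PhNTf2, −78 → 0 °C; sat. aq. NH4Cl
Reagents that add atoms: N-phenylbis(trifluoromethanesulfonimide), O=S(=O)(N(c1ccccc1)S(=O)(=O)C(F)(F)F)C(F)(F)F
Why: Conjugate hydride reduction of the β-unsubstituted cyclohexenone gives only the enolate that points toward the future C4, and O-triflation of this enolate fixes the double bond there without touching the stereocentres.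

Step 12
Reactants: 20 (4R,5R)-4-chloro-5-methyl-5-vinylcyclohex-1-en-1-yl trifluoromethanesulfonate; 21 carbon monoxide
Product: 22 methyl (4R,5R)-4-chloro-5-methyl-5-vinylcyclohex-1-ene-1-carboxylate
Conditions: Pd(OAc)2 (5 mol %), PPh3 (10 mol %), CO (1 atm), MeOH, Et3N, DMF, 50 °C
Reagents that add atoms: methanol, CO
Why: Palladium-catalysed methoxycarbonylation of an enol triflate (oxidative addition to zerovalent palladium, CO insertion, methanolysis) installs the exocyclic carbon of C3, the unactivated secondary chloride being inert to palladium.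

Step 13
Reactants: 22 methyl (4R,5R)-4-chloro-5-methyl-5-vinylcyclohex-1-ene-1-carboxylate
Product: 24 methyl (4R,5R)-4-chloro-5-formyl-5-methylcyclohex-1-ene-1-carboxylate, via ozonide 23 (not isolated)
Conditions: O3, CH2Cl2, −78 °C (Sudan red indicator); then PPh3, −78 → 23 °C
Reagents that add atoms: ozone, [O-][O+]=O
Why: Ozonolysis should be chemoselective for the electron-rich monosubstituted vinyl group over the electron-poor trisubstituted enoate (dye end point), and reductive cleavage of the ozonide gives a non-enolisable aldehyde.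

Step 14
Reactants: 24 methyl (4R,5R)-4-chloro-5-formyl-5-methylcyclohex-1-ene-1-carboxylate; 25 chloroform
Product: 26 methyl (4R,5R)-4-chloro-5-[(E)-2-chlorovinyl]-5-methylcyclohex-1-ene-1-carboxylate
Conditions: CrCl2 (6 equiv), CHCl3 (2 equiv), THF, 65 °C
Reagents that add atoms: none
Why: Takai–Utimoto olefination, in which the geminal dichromium species formed from chloroform and divalent chromium adds to the aldehyde and eliminates to the (E)-chloroalkene, while the ester and the unactivated secondary chloride are inert to divalent chromium.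

Step 15
Reactants: 26 methyl (4R,5R)-4-chloro-5-[(E)-2-chlorovinyl]-5-methylcyclohex-1-ene-1-carboxylate
Product: 27 [(4R,5R)-4-chloro-5-[(E)-2-chlorovinyl]-5-methylcyclohex-1-en-1-yl]methanol
Conditions: i-Bu2AlH (2.5 equiv), CH2Cl2, −78 °C; aq. potassium sodium tartrate
Reagents that add atoms: none
Why: 1,2-Reduction of the α,β-unsaturated ester by i-Bu2AlH gives the primary allylic alcohol, and neither the chloroalkene nor the alkyl chloride reacts at −78 °C.

Step 16
Reactants: 27 [(4R,5R)-4-chloro-5-[(E)-2-chlorovinyl]-5-methylcyclohex-1-en-1-yl]methanol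
Product: 28 [(1R,3R,4R,6R)-4-chloro-3-[(E)-2-chlorovinyl]-3-methyl-7-oxabicyclo[4.1.0]heptan-1-yl]methanol
Conditions: Ti(Oi-Pr)4 (10 mol %), D-(−)-diisopropyl tartrate (12 mol %), t-BuOOH (2 equiv, decane), 4 Å MS, CH2Cl2, −20 °C
Reagents that add atoms: tert-butyl hydroperoxide, CC(C)(C)OO
Why: Sharpless asymmetric epoxidation, in which the D-tartrate complex delivers oxygen under reagent control to the face of the 1-cyclohexenylmethanol unit that is cis to the methyl group and anti to the chlorovinyl group and ring chlorine, the electron-poor chloroalkene being unreactive.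

Step 17
Reactants: 28 [(1R,3R,4R,6R)-4-chloro-3-[(E)-2-chlorovinyl]-3-methyl-7-oxabicyclo[4.1.0]heptan-1-yl]methanol
Product: 29 (1R,2S,4R,5R)-2,5-dichloro-4-[(E)-2-chlorovinyl]-2-(hydroxymethyl)-4-methylcyclohexan-1-ol
Conditions: HCl (2 M in Et2O, 1.5 equiv), CH2Cl2, −40 → 0 °C
Reagents that add atoms: hydrogen chloride, Cl
Why: Acid-mediated oxirane opening at the more substituted carbon (Fürst–Plattner trans-diaxial mode), in which chloride attacks the tertiary carbon anti to the oxygen and so inverts C3 to the chloride cis to the chlorovinyl group while C4 keeps its oxygen; the competing diaxial attack at C4 would have to pass a syn-axial ring chlorine.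

Step 18
Reactants: 29 (1R,2S,4R,5R)-2,5-dichloro-4-[(E)-2-chlorovinyl]-2-(hydroxymethyl)-4-methylcyclohexan-1-ol
Product: 31 (1S,2S,4R,5R)-2-bromo-1-(bromomethyl)-1,4-dichloro-5-[(E)-2-chlorovinyl]-5-methylcyclohexane, via bis-triflate 30 (not isolated)
Conditions: Tf2O (2.4 equiv), 2,6-lutidine (3 equiv), CH2Cl2, −78 °C; then n-Bu4NBr (6 equiv), toluene, −78 → 40 °C
Reagents that add atoms: tetrabutylammonium bromide, CCCC[N+](CCCC)(CCCC)CCCC.[Br-]
Why: Double SN2 displacement of triflates by bromide, in which the secondary triflate is inverted so that bromine ends cis to the tertiary chlorine (chlorine is a poor neighbouring group, so direct substitution should outrun chloronium formation) and the neopentyl-type primary triflate gives the bromomethyl group.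

**Compound list**

1 | 3-methylpent-2-en-4-yn-1-ol (E/Z mixture) | CC(=CCO)C#C | starting material
2 | 3-methylpenta-2,4-dien-1-ol | CC(=CCO)C=C | intermediate
3 | triethyl orthoacetate | CCOC(C)(OCC)OCC | starting material
4 | 1-ethoxy-1-[(3-methylpenta-2,4-dien-1-yl)oxy]ethene (ketene acetal) | C=C(OCC)OCC=C(C)C=C | intermediate
5 | ethyl 3-methyl-3-vinylpent-4-enoate | CCOC(=O)CC(C)(C=C)C=C | intermediate
6 | N-methoxy-N,3-dimethyl-3-vinylpent-4-enamide | CON(C)C(=O)CC(C)(C=C)C=C | intermediate
7 | allylmagnesium bromide | C=CC[Mg]Br | starting material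
8 | bromomagnesium 4-[methoxy(methyl)amino]-6-methyl-6-vinylocta-1,7-dien-4-olate (chelated tetrahedral adduct) | C=CCC(O[Mg]Br)(N(C)OC)CC(C)(C=C)C=C | intermediate
9 | 6-methyl-6-vinylocta-1,7-dien-4-one | C=CCC(=O)CC(C)(C=C)C=C | intermediate
10 | 1,2-bis(trimethylsilyloxy)ethane | C[Si](C)(C)OCCO[Si](C)(C)C | starting material
11 | 2-allyl-2-(2-methyl-2-vinylbut-3-en-1-yl)-1,3-dioxolane | C=CCC1(OCCO1)CC(C)(C=C)C=C | intermediate
12 | (R)-7-methyl-7-vinyl-1,4-dioxaspiro[4.5]dec-8-ene | C[C@]1(C=C)CC2(OCCO2)CC=C1 | intermediate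
13 | (7R)-8-hydroperoxy-7-methyl-7-vinyl-1,4-dioxaspiro[4.5]dec-9-ene (both C8 epimers) | C[C@]1(C=C)CC2(OCCO2)C=CC1OO | intermediate
14 | (7R)-7-methyl-7-vinyl-1,4-dioxaspiro[4.5]dec-9-en-8-yl peracetate (both C8 epimers) | C[C@]1(C=C)CC2(OCCO2)C=CC1OOC(C)=O | intermediate
15 | (R)-7-methyl-7-vinyl-1,4-dioxaspiro[4.5]dec-9-en-8-one | C[C@]1(C=C)CC2(OCCO2)C=CC1=O | intermediate
16 | (7R,8S)-7-methyl-7-vinyl-1,4-dioxaspiro[4.5]dec-9-en-8-ol | C[C@]1(C=C)CC2(OCCO2)C=C[C@@H]1O | intermediate
17 | (7R,8R)-8-chloro-7-methyl-7-vinyl-1,4-dioxaspiro[4.5]dec-9-ene | C[C@]1(C=C)CC2(OCCO2)C=C[C@H]1Cl | intermediate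
18 | (4R,5R)-4-chloro-5-methyl-5-vinylcyclohex-2-en-1-one | C[C@]1(C=C)CC(=O)C=C[C@H]1Cl | intermediate
19 | lithium (4R,5R)-4-chloro-5-methyl-5-vinylcyclohex-1-en-1-olate | C[C@]1(C=C)CC([O-])=CC[C@H]1Cl.[Li+] | intermediate
20 | (4R,5R)-4-chloro-5-methyl-5-vinylcyclohex-1-en-1-yl trifluoromethanesulfonate | C[C@]1(C=C)CC(OS(=O)(=O)C(F)(F)F)=CC[C@H]1Cl | intermediate
21 | carbon monoxide | [C-]#[O+] | starting material
22 | methyl (4R,5R)-4-chloro-5-methyl-5-vinylcyclohex-1-ene-1-carboxylate | C[C@]1(C=C)CC(C(=O)OC)=CC[C@H]1Cl | intermediate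
23 | methyl (4R,5R)-4-chloro-5-methyl-5-(1,2,4-trioxolan-3-yl)cyclohex-1-ene-1-carboxylate (ozonide, trioxolane carbon unassigned) | C[C@]1(C2OOCO2)CC(C(=O)OC)=CC[C@H]1Cl | intermediate
24 | methyl (4R,5R)-4-chloro-5-formyl-5-methylcyclohex-1-ene-1-carboxylate | C[C@]1(C=O)CC(C(=O)OC)=CC[C@H]1Cl | intermediate
25 | chloroform | ClC(Cl)Cl | starting material
26 | methyl (4R,5R)-4-chloro-5-[(E)-2-chlorovinyl]-5-methylcyclohex-1-ene-1-carboxylate | C[C@]1(/C=C/Cl)CC(C(=O)OC)=CC[C@H]1Cl | intermediate
27 | [(4R,5R)-4-chloro-5-[(E)-2-chlorovinyl]-5-methylcyclohex-1-en-1-yl]methanol | C[C@]1(/C=C/Cl)CC(CO)=CC[C@H]1Cl | intermediate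
28 | [(1R,3R,4R,6R)-4-chloro-3-[(E)-2-chlorovinyl]-3-methyl-7-oxabicyclo[4.1.0]heptan-1-yl]methanol | C[C@]1(/C=C/Cl)C[C@]2(CO)O[C@@H]2C[C@H]1Cl | intermediate
29 | (1R,2S,4R,5R)-2,5-dichloro-4-[(E)-2-chlorovinyl]-2-(hydroxymethyl)-4-methylcyclohexan-1-ol | C[C@]1(/C=C/Cl)C[C@](Cl)(CO)[C@H](O)C[C@H]1Cl | intermediate
30 | (1R,2S,4R,5R)-2,5-dichloro-4-[(E)-2-chlorovinyl]-4-methyl-2-{[(trifluoromethanesulfonyl)oxy]methyl}cyclohexyl trifluoromethanesulfonate | C[C@]1(/C=C/Cl)C[C@](Cl)(COS(=O)(=O)C(F)(F)F)[C@H](OS(=O)(=O)C(F)(F)F)C[C@H]1Cl | intermediate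
31 | (1S,2S,4R,5R)-2-bromo-1-(bromomethyl)-1,4-dichloro-5-[(E)-2-chlorovinyl]-5-methylcyclohexane | C[C@]1(/C=C/Cl)C[C@](Cl)(CBr)[C@@H](Br)C[C@H]1Cl | target

**Step count**

Total step count: 18.
Longest linear sequence: 18 steps (1 → 31).

**Steps most likely to fail**

Step 18. At the secondary carbon next to the fully substituted chlorinated carbon, loss of triflic acid toward C5 or ionisation with chlorine bridging (retention, or a 1,2-chlorine shift) may outpace direct displacement, and the neopentyl primary centre may lag behind. The fallback sets out from 28 and comes back at 31, and it introduces bromine by opening the oxirane instead of displacing a sulfonate. Ti(Oi-Pr)4 with diethylammonium bromide should open the 2,3-epoxy alcohol 28 at the ring carbon remote from the hydroxymethyl group, with inversion, to give (1R,2S,4R,5R)-2-bromo-4-chloro-5-[(E)-2-chlorovinyl]-1-(hydroxymethyl)-5-methylcyclohexan-1-ol F1. Mitsunobu cyclodehydration (PPh3, DIAD) activates the primary hydroxyl of this 1,2-diol and should close, with retention at the tertiary carbon, (3R,4S,6R,7R)-4-bromo-6-chloro-7-[(E)-2-chlorovinyl]-7-methyl-1-oxaspiro[2.5]octane F2. HCl in Et2O/CH2Cl2 should then open F2 at the tertiary carbon with inversion; in the chair that keeps the bromine and the ring chlorine equatorial the C–O bond is gauche to C–Br, so bromine cannot bridge. This gives [(1S,2S,4R,5R)-2-bromo-1,4-dichloro-5-[(E)-2-chlorovinyl]-5-methylcyclohexyl]methanol F3, and CBr4/PPh3 converts its primary alcohol into the bromide 31. The weak point of this detour is competition from chloride attack at the oxirane CH2.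

Step 9. Stereochemical fidelity may be lost if the allylic alkoxyphosphonium ionises (return of chloride on either face, or at C10), or if chloride exchange epimerises the product. The fallback sets out from 12 and comes back at 17, and it transfers chirality across the allyl system instead of inverting at C8. SeO2 with t-BuOOH should hydroxylate the only allylic methylene of 12 to give (7R)-7-methyl-7-vinyl-1,4-dioxaspiro[4.5]dec-8-en-10-ol F4 as both C10 epimers. Dess–Martin oxidation gives (R)-7-methyl-7-vinyl-1,4-dioxaspiro[4.5]dec-8-en-10-one F5, and CBS reduction with the (R)-oxazaborolidine and catecholborane should set (7R,10S)-7-methyl-7-vinyl-1,4-dioxaspiro[4.5]dec-8-en-10-ol F6. SOCl2 in Et2O without base converts F6 into (7R,10S)-7-methyl-7-vinyl-1,4-dioxaspiro[4.5]dec-8-en-10-yl chlorosulfite F7, which should collapse by the syn SNi′ pathway: chlorine is delivered to C8 on the face the oxygen leaves, the ketal disfavouring return at C10, to give 17.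

Step 17. Regiocontrol may be poor: chloride may attack the secondary oxirane carbon, or the tertiary carbon may lose a proton instead of capturing chloride because the axial approach is syn to the chlorovinyl group. The fallback sets out from 28 and comes back at 29, and it moves the oxirane to the exocyclic position so that the ring carbinol carbon can no longer compete. I2, PPh3 and imidazole should convert 28 into (1S,3R,4R,6R)-4-chloro-3-[(E)-2-chlorovinyl]-1-(iodomethyl)-3-methyl-7-oxabicyclo[4.1.0]heptane F8. Zinc dust in EtOH (reductive oxirane opening) gives the transposed allylic alcohol (1R,4R,5R)-5-chloro-4-[(E)-2-chlorovinyl]-4-methyl-2-methylenecyclohexan-1-ol F9 with the carbinol configuration retained. VO(acac)2 with t-BuOOH should epoxidise syn to the hydroxyl to give (3R,4R,6R,7R)-6-chloro-7-[(E)-2-chlorovinyl]-7-methyl-1-oxaspiro[2.5]octan-4-ol F10. HCl in Et2O/CH2Cl2 then opens this 2,2-disubstituted oxirane at its tertiary carbon with inversion to give 29; the residual risk is chloride attack at the exocyclic CH2.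

Further compounds
F1 | step 18 | (1R,2S,4R,5R)-2-bromo-4-chloro-5-[(E)-2-chlorovinyl]-1-(hydroxymethyl)-5-methylcyclohexan-1-ol | C[C@]1(/C=C/Cl)C[C@@](O)(CO)[C@@H](Br)C[C@H]1Cl
F2 | step 18 | (3R,4S,6R,7R)-4-bromo-6-chloro-7-[(E)-2-chlorovinyl]-7-methyl-1-oxaspiro[2.5]octane | C[C@]1(/C=C/Cl)C[C@@]2(CO2)[C@@H](Br)C[C@H]1Cl
F3 | step 18 | [(1S,2S,4R,5R)-2-bromo-1,4-dichloro-5-[(E)-2-chlorovinyl]-5-methylcyclohexyl]methanol | C[C@]1(/C=C/Cl)C[C@](Cl)(CO)[C@@H](Br)C[C@H]1Cl
F4 | step 9 | (7R)-7-methyl-7-vinyl-1,4-dioxaspiro[4.5]dec-8-en-10-ol (both C10 epimers) | C[C@]1(C=C)CC2(OCCO2)C(O)C=C1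
F5 | step 9 | (R)-7-methyl-7-vinyl-1,4-dioxaspiro[4.5]dec-8-en-10-one | C[C@]1(C=C)CC2(OCCO2)C(=O)C=C1
F6 | step 9 | (7R,10S)-7-methyl-7-vinyl-1,4-dioxaspiro[4.5]dec-8-en-10-ol | C[C@]1(C=C)CC2(OCCO2)[C@@H](O)C=C1
F7 | step 9 | (7R,10S)-7-methyl-7-vinyl-1,4-dioxaspiro[4.5]dec-8-en-10-yl chlorosulfite | C[C@]1(C=C)CC2(OCCO2)[C@@H](OS(=O)Cl)C=C1
F8 | step 17 | (1S,3R,4R,6R)-4-chloro-3-[(E)-2-chlorovinyl]-1-(iodomethyl)-3-methyl-7-oxabicyclo[4.1.0]heptane | C[C@]1(/C=C/Cl)C[C@]2(CI)O[C@@H]2C[C@H]1Cl
F9 | step 17 | (1R,4R,5R)-5-chloro-4-[(E)-2-chlorovinyl]-4-methyl-2-methylenecyclohexan-1-ol | C[C@]1(/C=C/Cl)CC(=C)[C@H](O)C[C@H]1Cl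
F10 | step 17 | (3R,4R,6R,7R)-6-chloro-7-[(E)-2-chlorovinyl]-7-methyl-1-oxaspiro[2.5]octan-4-ol | C[C@]1(/C=C/Cl)C[C@@]2(CO2)[C@H](O)C[C@H]1Cl
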